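**Assumptions:** The SMILES defines the target, a (2S,3R,4R) 2-syringyl-4-guaiacylmethyl-tetrahydrofuran whose 3-CH2OH carries an (E)-ferulate. MeI, NBS, PivCl, CO, Br2, H2O and NaOMe are treated as reagents. The sense of induction in step 5 must be fixed by a test run; (R,R)-ligand is written and its antipode is used if it gives (S)-8.

## Retrosynthetic overview

1. Ester C–O last: chemoselective Mitsunobu esterification of the free lignan primary alcohol with ferulic acid (Heck reaction of bromoguaiacol with acrylic acid).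
2. Tetrahydrofuran (second ring made): acid closure of the benzylic C–O bond in a triol, obtained by LiAlH4 reduction of a trans aldol adduct of a β-(arylmethyl)-γ-butyrolactone with O-pivaloyl syringaldehyde.
3. γ-Lactone (first ring made): enantioselective CO-insertion ring expansion of a prochiral 3-(arylmethyl)oxetane, which sets the benzyl-bearing stereocentre.
4. Oxetane: hydroboration/Suzuki coupling of 3-methylideneoxetane with bromoguaiacol pivalate (from catechol); syringaldehyde from p-cresol.
5. Ring order: bought oxetane → γ-lactone → lactone opened by hydride → tetrahydrofuran.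

## Route

Step 1
Reactants: 1 catechol (benzene-1,2-diol)
Product: 2 guaiacol (2-methoxyphenol)
Conditions: MeI (1.0 equiv), K2CO3 (1.0 equiv), acetone, reflux; NaOH extraction, then acidify
Reagents that add atoms: iodomethane CI
Why: Williamson ether synthesis in which one equivalent of base gives the hydrogen-bonded monophenoxide that is methylated once, and phenolic guaiacol is separated from neutral veratrole and water-soluble catechol by extraction.

Step 2
Reactants: 2 guaiacol
Product: 3 4-bromo-2-methoxyphenol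
Conditions: NBS (1.0 equiv), MeCN, 0 °C → rt
Reagents that add atoms: N-bromosuccinimide O=C1CCC(=O)N1Br
Why: Electrophilic aromatic bromination in which the free OH is the stronger donor and directs bromine to its para position.

Step 3
Reactants: 3 4-bromo-2-methoxyphenol
Product: 4 4-bromo-2-methoxyphenyl pivalate
Conditions: PivCl (1.1 equiv), Et3N (1.3 equiv), DMAP (5 mol %), CH2Cl2, 0 °C → rt
Reagents that add atoms: pivaloyl chloride CC(C)(C)C(Cl)=O
Why: DMAP-catalysed O-acylation giving a hindered aryl ester that survives Pd coupling, the Lewis-acid/cobaltate step and LDA, and is later removed by the LiAlH4 of step 10 without a separate deprotection.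

Step 4
Reactants: 5 3-methylideneoxetane; 4 4-bromo-2-methoxyphenyl pivalate
Product: 7 2-methoxy-4-(oxetan-3-ylmethyl)phenyl pivalate, via 9-(oxetan-3-ylmethyl)-9-BBN 6 (not isolated)
Conditions: 5 (1.3 equiv), 9-BBN (0.5 M in THF, 1.3 equiv), 0 °C → rt, 3 h; then 4, PdCl2(dppf) (3 mol %), K3PO4 (3 equiv), H2O (5 equiv), DMF, 50 °C
Reagents that add atoms: none
Why: Anti-Markovnikov hydroboration of the 1,1-disubstituted alkene followed by B-alkyl Suzuki–Miyaura coupling, with a mild phosphate base that leaves the oxetane and the hindered aryl ester intact.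

Step 5
Reactants: 7 2-methoxy-4-(oxetan-3-ylmethyl)phenyl pivalate
Product: 8 2-methoxy-4-{[(3R)-5-oxooxolan-3-yl]methyl}phenyl pivalate
Conditions: [(R,R)-(salen)Cr(THF)2][Co(CO)4] (5 mol %; salen = N,N′-bis(3,5-di-tert-butylsalicylidene)cyclohexane-1,2-diamine), CO (60 bar), DME, 60 °C, 24 h
Reagents that add atoms: carbon monoxide [C-]#[O+]
Why: Proposed new method: enantioselective desymmetrising ring-expansion carbonylation of a prochiral 3-substituted oxetane, in which the C2-symmetric chiral Cr(III) cation binds the oxetane oxygen, [Co(CO)4]− opens one of the two enantiotopic CH2–O bonds by SN2 (the stepped salen pocket holds the arylmethyl arm in the open quadrant so only one CH2 is exposed), CO inserts into the alkyl–Co bond and the Cr-bound alkoxide closes on the acyl-cobalt to release the γ-lactone with no co-product; the stereocentre (R) is fixed at ring opening and cannot erode because it is never a reacting carbon; the closest known reaction types are the achiral Lewis-acid/[Co(CO)4]− carbonylative ring expansion of oxetanes to γ-butyrolactones, its chiral-salen variant that desymmetrises meso-epoxides to β-lactones, and (salen)metal-catalysed enantioselective opening of 3-substituted oxetanes by oxygen nucleophiles.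

Step 6
Reactants: 9 p-cresol (4-methylphenol)
Product: 12 3,5-dibromo-4-hydroxybenzaldehyde, via 2,6-dibromo-4-methylphenol 10 (not isolated), via 2,6-dibromo-4-(dibromomethyl)phenol 11 (not isolated)
Conditions: Br2 (2.0 equiv), o-dichlorobenzene, 30–40 °C; Br2 (2.0 equiv), 150–160 °C; then H2O, 100 °C
Reagents that add atoms: bromine BrBr; water O
Why: Electrophilic ring bromination at both positions ortho to OH at low temperature, then thermal side-chain dibromination and hydrolysis of the benzal bromide to the aldehyde, a one-pot sequence used on scale for this compound.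

Step 7
Reactants: 12 3,5-dibromo-4-hydroxybenzaldehyde
Product: 13 syringaldehyde (4-hydroxy-3,5-dimethoxybenzaldehyde)
Conditions: NaOMe (5 equiv), CuCl (10 mol %), MeOH/DMF, 115 °C; then aq. HCl
Reagents that add atoms: sodium methoxide C[O-].[Na+]
Why: Copper-catalysed Ullmann-type methoxylation of both aryl bromides, with the aldehyde protected from methoxide by its conjugation to the phenoxide.

Step 8
Reactants: 13 syringaldehyde
Product: 14 4-formyl-2,6-dimethoxyphenyl pivalate
Conditions: PivCl (1.3 equiv), Et3N (1.5 equiv), DMAP (10 mol %), CH2Cl2, rt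
Reagents that add atoms: pivaloyl chloride CC(C)(C)C(Cl)=O
Why: O-acylation that removes the acidic phenol (a phenoxide would consume enolate and deactivate the aldehyde) and installs a group cleaved by LiAlH4 in step 10.

Step 9
Reactants: 8 2-methoxy-4-{[(3R)-5-oxooxolan-3-yl]methyl}phenyl pivalate; 14 4-formyl-2,6-dimethoxyphenyl pivalate
Product: 16 (3S,4R)-3-{hydroxy[3,5-dimethoxy-4-(pivaloyloxy)phenyl]methyl}-4-[3-methoxy-4-(pivaloyloxy)benzyl]oxolan-2-one (3,4-trans; both carbinol epimers), via lithium lactone enolate 15 (not isolated)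
Conditions: LDA (1.1 equiv), THF, −78 °C, 45 min; then 14 (1.1 equiv), −78 °C, 1 h; AcOH quench at −78 °C
Reagents that add atoms: none
Why: Lithium-enolate aldol addition in which the aldehyde approaches the enolate face anti to the β-arylmethyl group, setting C3 (S) trans to C4, while the carbinol centre forms as a mixture that is erased in step 10.

Step 10
Reactants: 16 trans aldol adduct
Product: 18 4-[(2S,3R,4R)-4-(4-hydroxy-3-methoxybenzyl)-3-(hydroxymethyl)oxolan-2-yl]-2,6-dimethoxyphenol, via lignan triol 17 (not isolated)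
Conditions: LiAlH4 (5 equiv), THF, 0 °C → rt, 4 h; then 0 °C, 2 M HCl to pH 1, rt, 1 h
Reagents that add atoms: none
Why: Hydride reduction opens the lactone to the 1,4-diol and cleaves both pivalates, then mild acid ionises the p-hydroxybenzylic alcohol and the CH2OH on the benzyl-bearing carbon closes the tetrahydrofuran (SN1 cycloetherification), which places the aryl trans to the neighbouring CH2OH (2S) under reversible conditions whatever the carbinol configuration, the trans lactone geometry becoming 3,4-cis in the new ring.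

Step 11
Reactants: 3 4-bromo-2-methoxyphenol; 19 acrylic acid
Product: 20 (E)-ferulic acid
Conditions: Pd(OAc)2 (2 mol %), P(o-tol)3 (6 mol %), Et3N (3 equiv), DMF, 100 °C; then aq. HCl
Reagents that add atoms: none
Why: Mizoroki–Heck reaction whose syn insertion and syn β-hydride elimination give the E alkene.

Step 12
Reactants: 18 lignan alcohol; 20 (E)-ferulic acid
Product: 21 [(2S,3R,4R)-2-(4-hydroxy-3,5-dimethoxyphenyl)-4-(4-hydroxy-3-methoxybenzyl)oxolan-3-yl]methyl (2E)-3-(4-hydroxy-3-methoxyphenyl)prop-2-enoate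
Conditions: 20 (1.2 equiv), PPh3 (1.3 equiv), DIAD (1.3 equiv, added last), THF, 0 °C → rt
Reagents that add atoms: none
Why: Mitsunobu esterification in which only the carboxylic acid (pKa about 4.5) is acidic enough to protonate the betaine and its carboxylate displaces the primary alkoxyphosphonium, so the three phenols (pKa about 10) stay free and no stereocentre is touched.

## Compound list

1 | catechol (benzene-1,2-diol) | Oc1ccccc1O | starting material
2 | guaiacol (2-methoxyphenol) | COc1ccccc1O | intermediate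
3 | 4-bromo-2-methoxyphenol | COc1cc(Br)ccc1O | intermediate
4 | 4-bromo-2-methoxyphenyl pivalate | COc1cc(Br)ccc1OC(=O)C(C)(C)C | intermediate
5 | 3-methylideneoxetane | C=C1COC1 | starting material
6 | 9-(oxetan-3-ylmethyl)-9-borabicyclo[3.3.1]nonane | C1OCC1CB1C2CCCC1CCC2 | intermediate
7 | 2-methoxy-4-(oxetan-3-ylmethyl)phenyl pivalate | COc1cc(CC2COC2)ccc1OC(=O)C(C)(C)C | intermediate
8 | 2-methoxy-4-{[(3R)-5-oxooxolan-3-yl]methyl}phenyl pivalate | O=C1C[C@@H](Cc2ccc(OC(=O)C(C)(C)C)c(OC)c2)CO1 | intermediate
9 | p-cresol (4-methylphenol) | Cc1ccc(O)cc1 | starting material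
10 | 2,6-dibromo-4-methylphenol | Cc1cc(Br)c(O)c(Br)c1 | intermediate
11 | 2,6-dibromo-4-(dibromomethyl)phenol | BrC(Br)c1cc(Br)c(O)c(Br)c1 | intermediate
12 | 3,5-dibromo-4-hydroxybenzaldehyde | O=Cc1cc(Br)c(O)c(Br)c1 | intermediate
13 | syringaldehyde (4-hydroxy-3,5-dimethoxybenzaldehyde) | COc1cc(C=O)cc(OC)c1O | intermediate
14 | 4-formyl-2,6-dimethoxyphenyl pivalate | COc1cc(C=O)cc(OC)c1OC(=O)C(C)(C)C | intermediate
15 | lithium enolate of 8 | [Li]OC1=C[C@@H](Cc2ccc(OC(=O)C(C)(C)C)c(OC)c2)CO1 | intermediate
16 | (3S,4R)-3-{hydroxy[3,5-dimethoxy-4-(pivaloyloxy)phenyl]methyl}-4-[3-methoxy-4-(pivaloyloxy)benzyl]oxolan-2-one, carbinol epimers | O=C1[C@H](C(O)c2cc(OC)c(OC(=O)C(C)(C)C)c(OC)c2)[C@@H](Cc3ccc(OC(=O)C(C)(C)C)c(OC)c3)CO1 | intermediate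
17 | (2R,3R)-2-[hydroxy(4-hydroxy-3,5-dimethoxyphenyl)methyl]-3-(4-hydroxy-3-methoxybenzyl)butane-1,4-diol, carbinol epimers | OC[C@H](C(O)c1cc(OC)c(O)c(OC)c1)[C@@H](Cc2ccc(O)c(OC)c2)CO | intermediate
18 | 4-[(2S,3R,4R)-4-(4-hydroxy-3-methoxybenzyl)-3-(hydroxymethyl)oxolan-2-yl]-2,6-dimethoxyphenol | OC[C@H]1[C@@H](Cc2ccc(O)c(OC)c2)CO[C@@H]1c3cc(OC)c(O)c(OC)c3 | intermediate
19 | acrylic acid | C=CC(=O)O | starting material
20 | (E)-ferulic acid | COc1cc(/C=C/C(=O)O)ccc1O | intermediate
21 | [(2S,3R,4R)-2-(4-hydroxy-3,5-dimethoxyphenyl)-4-(4-hydroxy-3-methoxybenzyl)oxolan-3-yl]methyl (2E)-3-(4-hydroxy-3-methoxyphenyl)prop-2-enoate | COc1cc(/C=C/C(=O)OC[C@H]2[C@@H](Cc3ccc(O)c(OC)c3)CO[C@@H]2c2cc(OC)c(O)c(OC)c2)ccc1O | target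

## Step count and risks

Total steps: 12. Longest linear sequence: 8 (steps 1, 2, 3, 4, 5, 9, 10, 12).

**Step 5 (new reaction; turnover and enantioselectivity are unproven).** The fallback uses known chemistry, sets out from 4 and comes back at 8. Nickel-catalysed reductive cross-electrophile coupling of 4 (NiBr2·glyme, 4,4′-di-tert-butyl-2,2′-bipyridine, Zn, NaI, DMA, 60 °C) with bought 3-(bromomethyl)cyclobutan-1-one F1 (seven non-hydrogen atoms) gives 2-methoxy-4-[(3-oxocyclobutyl)methyl]phenyl pivalate F2. The established asymmetric Baeyer–Villiger desymmetrisation of 3-substituted cyclobutanones (chiral Sc(III)–N,N′-dioxide with m-CPBA, a chiral phosphoric acid with aqueous H2O2, or a Baeyer–Villiger monooxygenase) then delivers 8, and the route continues at step 9.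

**Step 10 (one-pot reduction and cyclisation; acid may close the guaiacyl ring onto the benzylic cation to give an aryltetralin, or give C2 epimers).** The fallback sets out from 16 and comes back at 18, making the benzylic C–O bond oxidatively without acid. Hydrogenolysis of the benzylic hydroxyl of 16 (H2, Pd/C, AcOH, cat. HClO4) gives (3R,4R)-3-[3,5-dimethoxy-4-(pivaloyloxy)benzyl]-4-[3-methoxy-4-(pivaloyloxy)benzyl]oxolan-2-one F3. LiAlH4 reduction then gives (2R,3R)-2-(4-hydroxy-3,5-dimethoxybenzyl)-3-(4-hydroxy-3-methoxybenzyl)butane-1,4-diol F4. DDQ (1.0 equiv, dioxane, rt) oxidises the more electron-rich syringyl unit to its quinone methide, which is trapped by the 1,4-related CH2OH to give 18. The selectivity for the syringyl over the guaiacyl benzylic position is expected but not guaranteed.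

**Step 12 (chemoselectivity of the Mitsunobu reaction with three free phenols; β-branched primary alcohol).** The fallback sets out from 18 and 20 and comes back at 21. Phenol-selective acetylation of 18 (Ac2O, aqueous NaOH/THF, 0 °C) gives 4-[(2S,3R,4R)-2-(4-acetoxy-3,5-dimethoxyphenyl)-3-(hydroxymethyl)oxolan-4-yl]methyl-2-methoxyphenyl acetate F5. Acetylation of 20 gives (E)-4-O-acetylferulic acid F6. Carbodiimide coupling (EDC·HCl, DMAP, CH2Cl2) gives the tri-O-acetate of the target F7. Pyrrolidine then removes the three aryl acetates selectively in the presence of the alkyl cinnamate to give 21.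

## Further compounds

F1 | step 5 | 3-(bromomethyl)cyclobutan-1-one (bought coupling partner) | O=C1CC(CBr)C1
F2 | step 5 | 2-methoxy-4-[(3-oxocyclobutyl)methyl]phenyl pivalate | COc1cc(CC2CC(=O)C2)ccc1OC(=O)C(C)(C)C
F3 | step 10 | (3R,4R)-3-[3,5-dimethoxy-4-(pivaloyloxy)benzyl]-4-[3-methoxy-4-(pivaloyloxy)benzyl]oxolan-2-one | O=C1[C@H](Cc2cc(OC)c(OC(=O)C(C)(C)C)c(OC)c2)[C@@H](Cc3ccc(OC(=O)C(C)(C)C)c(OC)c3)CO1
F4 | step 10 | (2R,3R)-2-(4-hydroxy-3,5-dimethoxybenzyl)-3-(4-hydroxy-3-methoxybenzyl)butane-1,4-diol | OC[C@H](Cc1cc(OC)c(O)c(OC)c1)[C@@H](Cc2ccc(O)c(OC)c2)CO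
F5 | step 12 | 4-[(2S,3R,4R)-2-(4-acetoxy-3,5-dimethoxyphenyl)-3-(hydroxymethyl)oxolan-4-yl]methyl-2-methoxyphenyl acetate | OC[C@H]1[C@@H](Cc2ccc(OC(C)=O)c(OC)c2)CO[C@@H]1c3cc(OC)c(OC(C)=O)c(OC)c3
F6 | step 12 | (E)-4-O-acetylferulic acid | COc1cc(/C=C/C(=O)O)ccc1OC(C)=O
F7 | step 12 | tri-O-acetate of 21 | COc1cc(/C=C/C(=O)OC[C@H]2[C@@H](Cc3ccc(OC(C)=O)c(OC)c3)CO[C@@H]2c4cc(OC)c(OC(C)=O)c(OC)c4)ccc1OC(C)=O
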